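**Overview**

1. Disconnections: the O7–isopropyl bond is cut last. Ring A is then cut across C4a–C5 and C8–C8a, which separates γ-pyrone 9 (rings B and C) from cyclobutenedione 12 (C5, C6-Me, C7-O and C8).
2. Enabling feature: ring A is hexasubstituted, with oxygens at C5 and C8 para to each other, C6-Me and C7-O between them, and the C4a=C8a edge shared with ring C. The four ring carbons of an alkoxy(methyl)cyclobutenone give this hydroquinone monoether pattern when they expand across the C5=C6 alkene of a 4-pyranone.
3. Forward order: ring B is bought as 4-bromoanisole. Ring C is grown from furfural by aryl Grignard addition, Achmatowicz ring expansion, maltol-type isomerisation and O-methylation. The four-membered ring is joined to pyranone C6 (future C8a), ring A closes last by thermal ring expansion, and the isopropyl group is removed.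
4. Stereochemistry: the target has no stereocentre. Every sp3 centre made on the way is carried racemic or as a mixture and is erased on aromatisation.

Key step: step 10

Remark: the target SMILES shows no stereocentre, so the compound is treated as achiral. Locants C2 to C8a refer to the flavone skeleton; "pyranone C5/C6" refers to the monocyclic 4H-pyran-4-one 9.

**Route**

Step 1
Reactants: 1 furfural; 2 4-bromoanisole
Product: 4 (±)-furan-2-yl(4-methoxyphenyl)methanol, via 4-methoxyphenylmagnesium bromide 3 (not isolated)
Conditions: Mg, I2 (cat.), THF, reflux; then 1, 0 °C to rt; aq. NH4Cl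
Reagents that add atoms: none
Why: Grignard formation and 1,2-addition to the aldehyde are routine, and the new carbinol centre forms without control and is carried racemic because it is destroyed in step 5.

Step 2
Reactants: 4 (±)-furan-2-yl(4-methoxyphenyl)methanol
Product: 5 6-hydroxy-2-(4-methoxyphenyl)-2H-pyran-3(6H)-one (racemic, mixture of C6 epimers)
Conditions: NBS, NaHCO3, THF/H2O (4:1), 0 °C
Reagents that add atoms: water, O
Why: Achmatowicz rearrangement, in which bromonium attack at furan C5 and capture by water give a dihydroxydihydrofuran that opens to the ene-dione and recloses through the carbinol oxygen to the pyranone hemiacetal; the anomeric centre forms as a mixture, which does not matter.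

Step 3
Reactants: 5 6-hydroxy-2-(4-methoxyphenyl)-2H-pyran-3(6H)-one
Product: 6 6-methoxy-2-(4-methoxyphenyl)-2H-pyran-3(6H)-one (racemic, anomeric mixture)
Conditions: HC(OMe)3, BF3·OEt2 (cat.), CH2Cl2, 0 °C
Reagents that add atoms: trimethyl orthoformate, COC(OC)OC
Why: Acid-catalysed acetal exchange through the ring oxocarbenium ion (Fischer-type glycosidation with the orthoester as methanol source and water scavenger) caps the lactol so that the enone can face basic peroxide; the anomeric configuration is of no consequence.

Step 4
Reactants: 6 6-methoxy-2-(4-methoxyphenyl)-2H-pyran-3(6H)-one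
Product: 7 4,5-epoxy-6-methoxy-2-(4-methoxyphenyl)tetrahydropyran-3-one, also named 2-methoxy-4-(4-methoxyphenyl)-3,7-dioxabicyclo[4.1.0]heptan-5-one (racemic, diastereomer mixture)
Conditions: 30% aq. H2O2, NaOH (cat.), MeOH, 0 °C
Reagents that add atoms: hydrogen peroxide, OO
Why: Weitz–Scheffer nucleophilic epoxidation of the enone, with hydroperoxide expected to add at C5 anti to the C6 methoxy group; the epoxide stereocentres are erased in the next step.

Step 5
Reactants: 7 4,5-epoxy-6-methoxy-2-(4-methoxyphenyl)tetrahydropyran-3-one
Product: 8 3-hydroxy-2-(4-methoxyphenyl)-4H-pyran-4-one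
Conditions: 1 M aq. H2SO4, 1,4-dioxane, 90 °C
Reagents that add atoms: none
Why: Acid-mediated epoxy-ketone to diosphenol isomerisation with β-elimination of methanol (the maltol-type γ-pyrone synthesis), in which epoxide carbon C4 becomes the ring carbonyl, C5–C6 becomes the enol ether and the C3 ketone enolises toward benzylic C2, so all four sp3 centres vanish.

Step 6
Reactants: 8 3-hydroxy-2-(4-methoxyphenyl)-4H-pyran-4-one
Product: 9 3-methoxy-2-(4-methoxyphenyl)-4H-pyran-4-one
Conditions: MeI, K2CO3, acetone, reflux
Reagents that add atoms: iodomethane, CI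
Why: Williamson O-methylation of the acidic enolic 3-hydroxyl, the only alkylatable site of the pyranone.

Step 7
Reactants: 10 diisopropyl squarate (3,4-diisopropoxycyclobut-3-ene-1,2-dione)
Product: 12 3-isopropoxy-4-methylcyclobut-3-ene-1,2-dione, via 4-hydroxy-2,3-diisopropoxy-4-methylcyclobut-2-en-1-one 11 (not isolated)
Conditions: MeLi, THF, −78 °C; then aq. HCl, CH2Cl2, rt
Reagents that add atoms: methyllithium, [Li]C
Why: 1,2-Addition of the organolithium to one squarate carbonyl followed by acid-induced 1,3-carbonyl transposition with loss of isopropanol is the standard entry to 3-alkoxy-4-alkylcyclobutenediones.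

Step 8
Reactants: 9 3-methoxy-2-(4-methoxyphenyl)-4H-pyran-4-one; 12 3-isopropoxy-4-methylcyclobut-3-ene-1,2-dione
Product: 14 (±)-4-hydroxy-3-isopropoxy-4-[5-methoxy-6-(4-methoxyphenyl)-4-oxo-4H-pyran-2-yl]-2-methylcyclobut-2-en-1-one, via 6-lithiopyranone 13 (not isolated)
Conditions: lithium 2,2,6,6-tetramethylpiperidide (from 2,2,6,6-tetramethylpiperidine and n-BuLi), THF, −78 °C, 10 min; then 12, −78 °C; aq. NH4Cl
Reagents that add atoms: none
Why: Proposed new method: C6–H of 9 is the only ring C–H alpha to the ring oxygen (C2 carries the aryl group), so a hindered non-nucleophilic amide should remove it kinetically at −78 °C to give alkenyllithium 13, which should add to the ketone-like carbonyl of 12 (the one next to the isopropoxy-bearing carbon, not the vinylogous ester carbonyl) and set the quaternary carbinol as a racemate; the closest known reaction types are the C2-lithiation of chromones with hindered lithium amides and the 1,2-addition of alkenyl- and heteroaryllithiums to 3-alkoxycyclobutenediones.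

Step 9
Reactants: 14 (±)-4-hydroxy-3-isopropoxy-4-[5-methoxy-6-(4-methoxyphenyl)-4-oxo-4H-pyran-2-yl]-2-methylcyclobut-2-en-1-one
Product: 15 (±)-3-isopropoxy-4-methoxy-4-[5-methoxy-6-(4-methoxyphenyl)-4-oxo-4H-pyran-2-yl]-2-methylcyclobut-2-en-1-one
Conditions: MeI, Ag2O, MeCN, rt, dark
Reagents that add atoms: iodomethane, CI
Why: Purdie methylation alkylates the tertiary carbinol under nearly neutral conditions that spare the base- and heat-sensitive cyclobutenone, and it fixes the future C8 oxygen as its methyl ether before ring A exists.

Step 10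
Reactants: 15 (±)-3-isopropoxy-4-methoxy-4-[5-methoxy-6-(4-methoxyphenyl)-4-oxo-4H-pyran-2-yl]-2-methylcyclobut-2-en-1-one
Product: 18 5-hydroxy-7-isopropoxy-3,8-dimethoxy-2-(4-methoxyphenyl)-6-methyl-4H-chromen-4-one, via dienylketene 16 (not isolated), via cyclohexadienone 17 (not isolated)
Conditions: degassed p-xylene, 138 °C, Ar
Reagents that add atoms: none
Why: Heating should open the cyclobutenone by conrotatory 4π electrocyclic cleavage of the bond between the quaternary carbon and the carbonyl to give dienylketene 16, whose ketene carbon (future C5) then bonds to pyranone C5 (future C4a) to give cyclohexadienone 17, which enolises to phenol 18. The closest known reaction type is the Moore rearrangement of 4-aryl-, 4-heteroaryl- and 4-alkenyl-4-alkoxycyclobutenones to hydroquinone monoethers, run here with the C5=C6 alkene of a γ-pyrone as the 2π partner. Ring A, a six-membered carbocycle, closes by thermal disrotatory 6π electrocyclisation that forms the C4a–C5 bond, the C8–C8a bond being in place since step 8. No stereocentre remains, because the quaternary carbon of 15 becomes sp2 C8 and the C4a–H centre of 17 is lost on tautomerisation, which is driven by aromatisation and by the hydrogen bond from the new 5-OH to the C4 carbonyl. The step needs torquoselectivity and regioselectivity: the methoxy donor on the breaking bond should rotate outward so that the pyranonyl group turns inward toward the ketene, and pyranone C6 has C5–H as its only carbon neighbour, so only one closure is possible, with matched polarity (C5 is the nucleophilic α-carbon of the vinylogous ester and the ketene carbon is electrophilic). The substituent order 5-OH, 6-Me, 7-O-iPr, 8-OMe follows from the addition regiochemistry of step 8 and the methylation of step 9, so no phenol has to be differentiated afterwards.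

Step 11
Reactants: 18 5-hydroxy-7-isopropoxy-3,8-dimethoxy-2-(4-methoxyphenyl)-6-methyl-4H-chromen-4-one
Product: 19 5,7-dihydroxy-3,8-dimethoxy-2-(4-methoxyphenyl)-6-methyl-4H-chromen-4-one
Conditions: BCl3, CH2Cl2, −78 to 0 °C; then H2O
Reagents that add atoms: none
Why: Lewis-acid ether cleavage with BCl3 removes a secondary alkyl aryl ether much faster than methyl ethers at low temperature, and the 5-hydroxyl is tied up as a boron chelate with the C4 carbonyl, so only the 7-isopropyl group should be lost.

**Compound list**

1 | furfural | O=Cc1ccco1 | starting material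
2 | 4-bromoanisole | COc1ccc(Br)cc1 | starting material
3 | 4-methoxyphenylmagnesium bromide | COc1ccc([Mg]Br)cc1 | intermediate
4 | (±)-furan-2-yl(4-methoxyphenyl)methanol | COc1ccc(C(O)c2ccco2)cc1 | intermediate
5 | 6-hydroxy-2-(4-methoxyphenyl)-2H-pyran-3(6H)-one, racemic, C6 epimer mixture | COc1ccc(C2OC(O)C=CC2=O)cc1 | intermediate
6 | 6-methoxy-2-(4-methoxyphenyl)-2H-pyran-3(6H)-one, racemic, anomeric mixture | COc1ccc(C2OC(OC)C=CC2=O)cc1 | intermediate
7 | 4,5-epoxy-6-methoxy-2-(4-methoxyphenyl)tetrahydropyran-3-one, racemic, diastereomer mixture | COc1ccc(C2OC(OC)C3OC3C2=O)cc1 | intermediate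
8 | 3-hydroxy-2-(4-methoxyphenyl)-4H-pyran-4-one | COc1ccc(-c2occc(=O)c2O)cc1 | intermediate
9 | 3-methoxy-2-(4-methoxyphenyl)-4H-pyran-4-one | COc1ccc(-c2occc(=O)c2OC)cc1 | intermediate
10 | diisopropyl squarate | CC(C)OC1=C(OC(C)C)C(=O)C1=O | starting material
11 | 4-hydroxy-2,3-diisopropoxy-4-methylcyclobut-2-en-1-one, racemic | CC(C)OC1=C(OC(C)C)C(C)(O)C1=O | intermediate
12 | 3-isopropoxy-4-methylcyclobut-3-ene-1,2-dione | CC1=C(OC(C)C)C(=O)C1=O | intermediate
13 | 6-lithio-3-methoxy-2-(4-methoxyphenyl)-4H-pyran-4-one | COc1ccc(-c2oc([Li])cc(=O)c2OC)cc1 | intermediate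
14 | (±)-4-hydroxy-3-isopropoxy-4-[5-methoxy-6-(4-methoxyphenyl)-4-oxo-4H-pyran-2-yl]-2-methylcyclobut-2-en-1-one | COc1ccc(-c2oc(C3(O)C(OC(C)C)=C(C)C3=O)cc(=O)c2OC)cc1 | intermediate
15 | (±)-3-isopropoxy-4-methoxy-4-[5-methoxy-6-(4-methoxyphenyl)-4-oxo-4H-pyran-2-yl]-2-methylcyclobut-2-en-1-one | COc1ccc(-c2oc(C3(OC)C(OC(C)C)=C(C)C3=O)cc(=O)c2OC)cc1 | intermediate
16 | (3Z)-3-isopropoxy-4-methoxy-4-[5-methoxy-6-(4-methoxyphenyl)-4-oxo-4H-pyran-2-yl]-2-methylbuta-1,3-dien-1-one (pyranonyl group cis to C2) | CC(=C=O)/C(OC(C)C)=C(/OC)c1cc(=O)c(OC)c(-c2ccc(OC)cc2)o1 | intermediate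
17 | 7-isopropoxy-3,8-dimethoxy-2-(4-methoxyphenyl)-6-methyl-4aH-chromene-4,5-dione, racemic | COc1ccc(C2=C(OC)C(=O)C3C(=O)C(C)=C(OC(C)C)C(OC)=C3O2)cc1 | intermediate
18 | 5-hydroxy-7-isopropoxy-3,8-dimethoxy-2-(4-methoxyphenyl)-6-methyl-4H-chromen-4-one | COc1ccc(-c2oc3c(OC)c(OC(C)C)c(C)c(O)c3c(=O)c2OC)cc1 | intermediate
19 | 5,7-dihydroxy-3,8-dimethoxy-2-(4-methoxyphenyl)-6-methyl-4H-chromen-4-one | COc1ccc(-c2oc3c(OC)c(O)c(C)c(O)c3c(=O)c2OC)cc1 | target

**Step count**

Total step count: 11. Longest linear sequence: 10 steps (steps 1 to 6 and 8 to 11, from furfural and 4-bromoanisole); step 7 is a one-step side branch.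

**Steps most likely to fail**

Step 8 (proposed new method). The lithiated pyranone may add to unreacted 9, or break down before it is trapped, or the deprotonation may not be clean. The fallback uses known chemistry with reversed polarity: 9 serves as a Michael acceptor in a Hauser–Kraus annulation, for which chromones are established acceptors. It sets out from 9 and returns at 18.
- Commercial 3-methyltetronic acid would be etherified (isopropanol, TsOH, azeotropic removal of water) to 4-isopropoxy-3-methylfuran-2(5H)-one F1.
- F1 would be sulfenylated at C5 through its lithium dienolate (LiN(iPr)2, PhSSPh, THF, −78 °C) to 4-isopropoxy-3-methyl-5-(phenylsulfanyl)furan-2(5H)-one F2.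
- Oxidation (mCPBA, CH2Cl2) would give 4-isopropoxy-3-methyl-5-(phenylsulfonyl)furan-2(5H)-one F3.
- The anion of F3 (LiOtBu, THF, −78 °C to rt) should add to C6 of 9. The resulting enolate should acylate at pyranone C5 on the lactone carbonyl, sulfinate should be expelled, and the ene-dione should tautomerise.
- After reductive work-up (aq. Na2S2O4) this would give 5,8-dihydroxy-7-isopropoxy-3-methoxy-2-(4-methoxyphenyl)-6-methyl-4H-chromen-4-one F4.
- Methylation of the free, non-chelated 8-hydroxyl (one equivalent of MeI, K2CO3, acetone) would then give 18.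

Step 10. The methoxy group may rotate inward in part, giving a ketene that cannot cyclise and is lost to dimerisation or adventitious nucleophiles, or the methyl ether may degrade during the prolonged heating it needs. The fallback moves the ring expansion one step earlier and differentiates the two phenols afterwards by chelation. It sets out from 14 and returns at 18.
- The free carbinol 14, whose hydroxyl is the stronger outward-rotating donor, would be heated (toluene, 110 °C).
- Oxidative work-up (Ag2O) would give 7-isopropoxy-3-methoxy-2-(4-methoxyphenyl)-6-methyl-4H-chromene-4,5,8-trione F5, which is isolable.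
- Reduction (Na2S2O4, EtOAc/H2O) would give hydroquinone F4, and the same selective 8-O-methylation (MeI, K2CO3, acetone) would lead to 18.

Step 5. Acid may ionise the p-methoxybenzylic C2–O bond or cleave the ring faster than the epoxy ketone isomerises, and the preceding basic epoxidation may already erode material through the acidic C2–H. The fallback builds the aryl pyranone by cross-coupling. It sets out from 2 and returns at 9.
- Grignard reagent 3 (from 2) would be quenched with B(OMe)3 and hydrolysed to 4-methoxyphenylboronic acid F6.
- Commercial 3-hydroxy-4H-pyran-4-one would be brominated ortho to the hydroxyl (Br2, H2O, 0 °C) to 2-bromo-3-hydroxy-4H-pyran-4-one F7.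
- F7 would be methylated (MeI, K2CO3, acetone) to 2-bromo-3-methoxy-4H-pyran-4-one F8.
- Suzuki–Miyaura coupling of F6 with F8 (Pd(PPh3)4, K2CO3, dioxane/H2O, 90 °C) would give 9 directly.

**Further compounds**

F1 | step 8 | 4-isopropoxy-3-methylfuran-2(5H)-one | CC1=C(OC(C)C)COC1=O
F2 | step 8 | 4-isopropoxy-3-methyl-5-(phenylsulfanyl)furan-2(5H)-one, racemic | CC1=C(OC(C)C)C(Sc2ccccc2)OC1=O
F3 | step 8 | 4-isopropoxy-3-methyl-5-(phenylsulfonyl)furan-2(5H)-one, racemic | CC1=C(OC(C)C)C(S(=O)(=O)c2ccccc2)OC1=O
F4 | step 8 | 5,8-dihydroxy-7-isopropoxy-3-methoxy-2-(4-methoxyphenyl)-6-methyl-4H-chromen-4-one | COc1ccc(-c2oc3c(O)c(OC(C)C)c(C)c(O)c3c(=O)c2OC)cc1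
F5 | step 10 | 7-isopropoxy-3-methoxy-2-(4-methoxyphenyl)-6-methyl-4H-chromene-4,5,8-trione | COc1ccc(C2=C(OC)C(=O)C3=C(O2)C(=O)C(OC(C)C)=C(C)C3=O)cc1
F6 | step 5 | 4-methoxyphenylboronic acid | COc1ccc(B(O)O)cc1
F7 | step 5 | 2-bromo-3-hydroxy-4H-pyran-4-one | O=c1ccoc(Br)c1O
F8 | step 5 | 2-bromo-3-methoxy-4H-pyran-4-one | COc1c(Br)occc1=O
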